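Number the oxolane O1, C2 (attached to the catechol ring), C3 (its CH2OH carbon is C9), C4 (its side-chain carbinol is C7, attached to the guaiacyl ring) and C5. C5 and C9 are the two carbons that hold only oxygen and hydrogen, and they hang on neighbouring C3 and C4 just as the carbonyl carbons of a 2,3-disubstituted succinic anhydride hang on its sp3 carbons. The route therefore cuts C4–C5 and C3–C9 back to carbon monoxide: one catalytic operation carbonylates a trans-epoxide twice, inverts both epoxide carbons (fixing C3 and C4) and ties C5 to C9 through oxygen. The precursor is the trans-2,3-epoxide of an (E)-1,4-diarylbut-2-ene-1,4-diol with benzylated phenols, O–C2 as triethylsilyl ether and O–C7 as tert-butyldimethylsilyl ether.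

Key step: step 7

Assumption: (S)-BINOL/Ti(OiPr)4 is taken to send alkynylzinc to the Si face of an aryl aldehyde (giving (R)-4) and (+)-MIB to send alkenylzinc to the Re face (mirror of the (−)-MIB case); if Mosher ester analysis of 4 or 10 shows the opposite sense, the ligand antipode is used and nothing else changes.

Step 1
Reactants: 1 3,4-bis(benzyloxy)benzaldehyde; 2 ethynyl(trimethyl)silane
Product: 4 (1R)-1-[3,4-bis(benzyloxy)phenyl]-3-(trimethylsilyl)prop-2-yn-1-ol, via zinc acetylide 3 (not isolated)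
Conditions: 2, Et2Zn, Cy2NH (5 mol%), (S)-BINOL (20 mol%), Et2O, rt; then Ti(OiPr)4 (50 mol%); then 1, rt; aq. NH4Cl
Reagents that add atoms: none
Why: Catalytic enantioselective alkynylzinc addition to an aromatic aldehyde: the titanium–(S)-BINOL complex activates 1 and exposes its Si face to zinc acetylide 3, setting the C2 carbinol as R (the same arrangement in space is called S in 5), and direct addition avoids reducing an aryl alkynyl ketone, whose two unsaturated flanks are too alike for reliable hydride-face discrimination.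

Step 2
Reactants: 4 (1R)-1-[3,4-bis(benzyloxy)phenyl]-3-(trimethylsilyl)prop-2-yn-1-ol
Product: 5 (1S)-1-[3,4-bis(benzyloxy)phenyl]prop-2-yn-1-ol
Conditions: K2CO3 (cat.), MeOH, rt
Reagents that add atoms: none
Why: Base-catalysed methanolysis of the alkynyl C–Si bond (protodesilylation) frees the terminal alkyne without touching the carbinol, whose descriptor changes only because ethynyl ranks below aryl.

Step 3
Reactants: 5 (1S)-1-[3,4-bis(benzyloxy)phenyl]prop-2-yn-1-ol
Product: 6 {[(1S)-1-[3,4-bis(benzyloxy)phenyl]prop-2-yn-1-yl]oxy}triethylsilane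
Conditions: TESCl, imidazole, DMF, 0 °C
Reagents that add atoms: chlorotriethylsilane CC[Si](Cl)(CC)CC
Why: Imidazole-promoted O-silylation puts the small, labile silyl group on O–C2 now, so that C7–OH will later be the only free hydroxyl, and doing it after the C-desilylation keeps this ether away from methanolic base.

Step 4
Reactants: 6 {[(1S)-1-[3,4-bis(benzyloxy)phenyl]prop-2-yn-1-yl]oxy}triethylsilane; 7 4-(benzyloxy)-3-methoxybenzaldehyde
Product: 10 (1R,2E,4S)-4-[3,4-bis(benzyloxy)phenyl]-1-[4-(benzyloxy)-3-methoxyphenyl]-4-[(triethylsilyl)oxy]but-2-en-1-ol, via alkenylborane 8 (not isolated), via alkenylzinc 9 (not isolated)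
Conditions: Cy2BH, toluene, 0 °C to rt; then Me2Zn, (+)-MIB (5 mol%), −78 °C; then 7, −78 to −10 °C; aq. NH4Cl
Reagents that add atoms: none
Why: Asymmetric alkenylzinc addition to an aldehyde: syn-hydroboration of the terminal alkyne gives (E)-alkenylborane 8, boron-to-zinc exchange gives 9, and the zinc aminoalkoxide of (+)-MIB directs the alkenyl group to the Re face of 7, so the E geometry and (R)-C7 are set under catalyst control and the free hydroxyl ends up on C7, where the epoxidation needs it.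

Step 5
Reactants: 10 (1R,2E,4S)-4-[3,4-bis(benzyloxy)phenyl]-1-[4-(benzyloxy)-3-methoxyphenyl]-4-[(triethylsilyl)oxy]but-2-en-1-ol
Product: 11 (S)-[4-(benzyloxy)-3-methoxyphenyl][(2S,3R)-3-{(R)-[3,4-bis(benzyloxy)phenyl][(triethylsilyl)oxy]methyl}oxiran-2-yl]methanol
Conditions: Ti(OiPr)4 (0.2 equiv), L-(+)-DIPT (0.25 equiv), tBuOOH (2 equiv, in decane), 4 Å molecular sieves, CH2Cl2, −20 °C
Reagents that add atoms: tert-butyl hydroperoxide CC(C)(C)OO
Why: Sharpless asymmetric epoxidation directed by C7–OH: the epoxide oxygen needed for the later double inversion is erythro (anti) to O–C7 but threo to O–C2, so only C7–OH can direct it in the matched sense, and with L-(+)-DIPT the face preferred by the tartrate and by the (R)-carbinol coincide, which sets both epoxide carbons.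

Step 6
Reactants: 11 (S)-[4-(benzyloxy)-3-methoxyphenyl][(2S,3R)-3-{(R)-[3,4-bis(benzyloxy)phenyl][(triethylsilyl)oxy]methyl}oxiran-2-yl]methanol
Product: 12 tert-butyl{(S)-[4-(benzyloxy)-3-methoxyphenyl][(2R,3R)-3-{(R)-[3,4-bis(benzyloxy)phenyl][(triethylsilyl)oxy]methyl}oxiran-2-yl]methoxy}dimethylsilane
Conditions: TBSCl, imidazole, DMAP (cat.), DMF, rt
Reagents that add atoms: tert-butyl(chloro)dimethylsilane CC(C)(C)[Si](C)(C)Cl
Why: Standard silylation of the remaining secondary hydroxyl under non-acidic conditions leaves the epoxide and the triethylsilyl ether intact and gives two silyl ethers that can be told apart later.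

Step 7
Reactants: 12 tert-butyl{(S)-[4-(benzyloxy)-3-methoxyphenyl][(2R,3R)-3-{(R)-[3,4-bis(benzyloxy)phenyl][(triethylsilyl)oxy]methyl}oxiran-2-yl]methoxy}dimethylsilane; 13 carbon monoxide (2 equiv)
Product: 16 (3S,4S)-3-{(S)-[3,4-bis(benzyloxy)phenyl][(triethylsilyl)oxy]methyl}-4-{(R)-[4-(benzyloxy)-3-methoxyphenyl][(tert-butyldimethylsilyl)oxy]methyl}oxolane-2,5-dione, via C9-first β-lactone 14 (not isolated), via C5-first β-lactone 15 (not isolated)
Conditions: [(ClTPP)Al(THF)2][Co(CO)4] (5 mol%; ClTPP = meso-tetrakis(4-chlorophenyl)porphyrinate), CO (60 bar), 1,4-dioxane, 90 °C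
Reagents that add atoms: none
Why: Proposed new method: the aluminium cation binds the epoxide oxygen, [Co(CO)4]− opens the ring by backside attack at C3 (or C4), CO inserts into the new C–Co bond and the aluminium alkoxide displaces cobalt from the acyl group to give a cis-β-lactone (14 or 15); the same ion pair then activates that lactone, cobaltate cleaves its alkyl C–O bond by a second backside attack at the other carbon, CO inserts again and the aluminium carboxylate closes onto the acylcobalt. The closest known reaction type is the one-pot double carbonylation of simple alkyl-substituted epoxides to succinic anhydrides with this aluminium porphyrin/cobaltate ion pair in 1,4-dioxane; a 2,3-disubstituted epoxide carrying an α-silyloxybenzyl group on each carbon lies outside that scope. The five-membered anhydride ring closes by intramolecular O-acylation (5-exo-trig attack of the carboxylate oxygen on the acyl–cobalt carbon), which makes the C5–O–C9 link after the C3–C9 and C4–C5 bonds have formed. C3 and C4 are each set by one SN2 inversion, so their configuration follows solely from the trans-epoxide (trans-epoxide to cis-lactone to trans-anhydride) and no reagent control is needed. Regioselectivity of the first opening is irrelevant because 14 and 15 converge on 16; what the step needs is substitution with inversion in preference to ionisation, Lewis-acid isomerisation to a ketone, or β-elimination of silyloxide or hydride from the alkylcobalt species, and this is favoured by the non-benzylic, inductively deactivated epoxide carbons, the absence of free hydroxyl groups and a CO pressure high enough to make insertion fast.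

Step 8
Reactants: 16 (3S,4S)-3-{(S)-[3,4-bis(benzyloxy)phenyl][(triethylsilyl)oxy]methyl}-4-{(R)-[4-(benzyloxy)-3-methoxyphenyl][(tert-butyldimethylsilyl)oxy]methyl}oxolane-2,5-dione
Product: 18 (2S,3S,4S)-2-[3,4-bis(benzyloxy)phenyl]-4-{(R)-[4-(benzyloxy)-3-methoxyphenyl][(tert-butyldimethylsilyl)oxy]methyl}-5-oxooxolane-3-carboxylic acid, via hydroxy anhydride 17 (not isolated)
Conditions: HF·pyridine, pyridine, THF, 0 °C to rt
Reagents that add atoms: none
Why: Selective desilylation followed by intramolecular acylation: buffered HF·pyridine removes the triethylsilyl group much faster than the hindered tert-butyldimethylsilyl group, and the freed C2–OH opens the anhydride at C5 by 5-exo-trig attack (attack at C9 would need a four-membered ring), giving the γ-lactone acid without touching a stereocentre; any anhydride hydrolysed on work-up lactonises to the same acid.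

Step 9
Reactants: 18 (2S,3S,4S)-2-[3,4-bis(benzyloxy)phenyl]-4-{(R)-[4-(benzyloxy)-3-methoxyphenyl][(tert-butyldimethylsilyl)oxy]methyl}-5-oxooxolane-3-carboxylic acid
Product: 19 (3S,4R,5S)-5-[3,4-bis(benzyloxy)phenyl]-3-{(R)-[4-(benzyloxy)-3-methoxyphenyl][(tert-butyldimethylsilyl)oxy]methyl}-4-(hydroxymethyl)oxolan-2-one
Conditions: BH3·SMe2, THF, 0 °C to rt; then MeOH
Reagents that add atoms: none
Why: Chemoselective borane reduction of a carboxylic acid: BH3 reduces the C9 acid through its acyloxyborane far faster than the γ-lactone, and silyl and benzyl ethers are inert to it.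

Step 10
Reactants: 19 (3S,4R,5S)-5-[3,4-bis(benzyloxy)phenyl]-3-{(R)-[4-(benzyloxy)-3-methoxyphenyl][(tert-butyldimethylsilyl)oxy]methyl}-4-(hydroxymethyl)oxolan-2-one
Product: 20 (3S,4R,5S)-5-[3,4-bis(benzyloxy)phenyl]-3-{(R)-[4-(benzyloxy)-3-methoxyphenyl][(tert-butyldimethylsilyl)oxy]methyl}-4-{[(tert-butyldimethylsilyl)oxy]methyl}oxolan-2-one
Conditions: TBSCl, imidazole, DMF, 0 °C
Reagents that add atoms: tert-butyl(chloro)dimethylsilane CC(C)(C)[Si](C)(C)Cl
Why: Imidazole-promoted silylation of the primary C9–OH, done promptly so that this hydroxyl cannot translactonise onto C5 or compete in the later ring closure, installs a group that leaves together with the C7 silyl ether.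

Step 11
Reactants: 20 (3S,4R,5S)-5-[3,4-bis(benzyloxy)phenyl]-3-{(R)-[4-(benzyloxy)-3-methoxyphenyl][(tert-butyldimethylsilyl)oxy]methyl}-4-{[(tert-butyldimethylsilyl)oxy]methyl}oxolan-2-one
Product: 21 (1S,2R,3R)-1-[3,4-bis(benzyloxy)phenyl]-3-{(R)-[4-(benzyloxy)-3-methoxyphenyl][(tert-butyldimethylsilyl)oxy]methyl}-2-{[(tert-butyldimethylsilyl)oxy]methyl}butane-1,4-diol
Conditions: LiBH4, THF, 0 °C to rt; aq. NH4Cl
Reagents that add atoms: none
Why: Lactone reduction with LiBH4 gives the primary C5 alcohol and releases C2–OH; the hydride is mild enough to spare silyl and benzyl ethers, and reduction is faster than enolisation at C4.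

Step 12
Reactants: 21 (1S,2R,3R)-1-[3,4-bis(benzyloxy)phenyl]-3-{(R)-[4-(benzyloxy)-3-methoxyphenyl][(tert-butyldimethylsilyl)oxy]methyl}-2-{[(tert-butyldimethylsilyl)oxy]methyl}butane-1,4-diol
Product: 23 (2S,3R,4R)-2-[3,4-bis(benzyloxy)phenyl]-4-{(R)-[4-(benzyloxy)-3-methoxyphenyl][(tert-butyldimethylsilyl)oxy]methyl}-3-{[(tert-butyldimethylsilyl)oxy]methyl}oxolane, via monotosylate 22 (not isolated)
Conditions: TsCl (1.2 equiv), pyridine, DMAP (cat.), CH2Cl2, 0 to 40 °C
Reagents that add atoms: none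
Why: Selective sulfonylation of the primary C5–OH followed by intramolecular Williamson etherification: C2–OH displaces the tosylate at C5 in a 5-exo-tet closure, so no bond to a stereocentre is broken and C2 keeps its configuration, while the weak base avoids silyl migration.

Step 13
Reactants: 23 (2S,3R,4R)-2-[3,4-bis(benzyloxy)phenyl]-4-{(R)-[4-(benzyloxy)-3-methoxyphenyl][(tert-butyldimethylsilyl)oxy]methyl}-3-{[(tert-butyldimethylsilyl)oxy]methyl}oxolane
Product: 24 (R)-[4-(benzyloxy)-3-methoxyphenyl][(3R,4R,5S)-5-[3,4-bis(benzyloxy)phenyl]-4-(hydroxymethyl)oxolan-3-yl]methanol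
Conditions: Bu4NF, THF, 0 °C to rt
Reagents that add atoms: none
Why: Fluoride-induced cleavage of both silyl ethers under basic, non-ionising conditions, chosen because acid would ionise the electron-rich benzylic C7–OH towards cyclisation with C9–OH.

Step 14
Reactants: 24 (R)-[4-(benzyloxy)-3-methoxyphenyl][(3R,4R,5S)-5-[3,4-bis(benzyloxy)phenyl]-4-(hydroxymethyl)oxolan-3-yl]methanol
Product: 25 target
Conditions: H2 (1 atm), 10% Pd/C, NaHCO3 (trace), EtOAc–EtOH, rt
Reagents that add atoms: none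
Why: Catalytic hydrogenolysis of the three aryl benzyl ethers over Pd/C at 1 atm under buffered neutral conditions, which is much faster than cleavage of the benzylic C7–OH or C2–O1 bonds, frees the phenols last so that the polar target needs only filtration and evaporation.

Compound list
1 | 3,4-bis(benzyloxy)benzaldehyde | O=Cc1ccc(OCc2ccccc2)c(OCc2ccccc2)c1 | starting material
2 | ethynyl(trimethyl)silane | C#C[Si](C)(C)C | starting material
3 | ethyl[(trimethylsilyl)ethynyl]zinc | CC[Zn]C#C[Si](C)(C)C | intermediate (not isolated)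
4 | (1R)-1-[3,4-bis(benzyloxy)phenyl]-3-(trimethylsilyl)prop-2-yn-1-ol | C[Si](C)(C)C#C[C@H](O)c1ccc(OCc2ccccc2)c(OCc2ccccc2)c1 | intermediate
5 | (1S)-1-[3,4-bis(benzyloxy)phenyl]prop-2-yn-1-ol | C#C[C@H](O)c1ccc(OCc2ccccc2)c(OCc2ccccc2)c1 | intermediate
6 | {[(1S)-1-[3,4-bis(benzyloxy)phenyl]prop-2-yn-1-yl]oxy}triethylsilane | C#C[C@H](O[Si](CC)(CC)CC)c1ccc(OCc2ccccc2)c(OCc2ccccc2)c1 | intermediate
7 | 4-(benzyloxy)-3-methoxybenzaldehyde | COc1cc(C=O)ccc1OCc1ccccc1 | starting material
8 | [(1E,3S)-3-[3,4-bis(benzyloxy)phenyl]-3-[(triethylsilyl)oxy]prop-1-en-1-yl]dicyclohexylborane | B(/C=C/[C@H](O[Si](CC)(CC)CC)c1ccc(OCc2ccccc2)c(OCc2ccccc2)c1)(C1CCCCC1)C1CCCCC1 | intermediate (not isolated)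
9 | [(1E,3S)-3-[3,4-bis(benzyloxy)phenyl]-3-[(triethylsilyl)oxy]prop-1-en-1-yl](methyl)zinc | C[Zn]/C=C/[C@H](O[Si](CC)(CC)CC)c1ccc(OCc2ccccc2)c(OCc2ccccc2)c1 | intermediate (not isolated)
10 | (1R,2E,4S)-4-[3,4-bis(benzyloxy)phenyl]-1-[4-(benzyloxy)-3-methoxyphenyl]-4-[(triethylsilyl)oxy]but-2-en-1-ol | COc1cc([C@H](O)/C=C/[C@H](O[Si](CC)(CC)CC)c2ccc(OCc3ccccc3)c(OCc3ccccc3)c2)ccc1OCc1ccccc1 | intermediate
11 | (S)-[4-(benzyloxy)-3-methoxyphenyl][(2S,3R)-3-{(R)-[3,4-bis(benzyloxy)phenyl][(triethylsilyl)oxy]methyl}oxiran-2-yl]methanol (trans-epoxide) | COc1cc([C@H](O)[C@@H]2O[C@H]2[C@H](O[Si](CC)(CC)CC)c3ccc(OCc4ccccc4)c(OCc4ccccc4)c3)ccc1OCc1ccccc1 | intermediate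
12 | tert-butyl{(S)-[4-(benzyloxy)-3-methoxyphenyl][(2R,3R)-3-{(R)-[3,4-bis(benzyloxy)phenyl][(triethylsilyl)oxy]methyl}oxiran-2-yl]methoxy}dimethylsilane (trans-epoxide) | COc1cc([C@H](O[Si](C)(C)C(C)(C)C)[C@@H]2O[C@H]2[C@H](O[Si](CC)(CC)CC)c3ccc(OCc4ccccc4)c(OCc4ccccc4)c3)ccc1OCc1ccccc1 | intermediate
13 | carbon monoxide | [C-]#[O+] | starting material
14 | (3S,4R)-3-{(S)-[3,4-bis(benzyloxy)phenyl][(triethylsilyl)oxy]methyl}-4-{(S)-[4-(benzyloxy)-3-methoxyphenyl][(tert-butyldimethylsilyl)oxy]methyl}oxetan-2-one (cis-β-lactone, first CO on C3) | COc1cc([C@H](O[Si](C)(C)C(C)(C)C)[C@@H]2OC(=O)[C@@H]2[C@H](O[Si](CC)(CC)CC)c3ccc(OCc4ccccc4)c(OCc4ccccc4)c3)ccc1OCc1ccccc1 | intermediate (not isolated)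
15 | (3S,4R)-3-{(R)-[4-(benzyloxy)-3-methoxyphenyl][(tert-butyldimethylsilyl)oxy]methyl}-4-{(R)-[3,4-bis(benzyloxy)phenyl][(triethylsilyl)oxy]methyl}oxetan-2-one (cis-β-lactone, first CO on C4) | COc1cc([C@H](O[Si](C)(C)C(C)(C)C)[C@H]2C(=O)O[C@H]2[C@H](O[Si](CC)(CC)CC)c3ccc(OCc4ccccc4)c(OCc4ccccc4)c3)ccc1OCc1ccccc1 | intermediate (not isolated)
16 | (3S,4S)-3-{(S)-[3,4-bis(benzyloxy)phenyl][(triethylsilyl)oxy]methyl}-4-{(R)-[4-(benzyloxy)-3-methoxyphenyl][(tert-butyldimethylsilyl)oxy]methyl}oxolane-2,5-dione (trans-anhydride) | COc1cc([C@H](O[Si](C)(C)C(C)(C)C)[C@H]2C(=O)OC(=O)[C@@H]2[C@H](O[Si](CC)(CC)CC)c3ccc(OCc4ccccc4)c(OCc4ccccc4)c3)ccc1OCc1ccccc1 | intermediate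
17 | (3S,4S)-3-{(S)-[3,4-bis(benzyloxy)phenyl](hydroxy)methyl}-4-{(R)-[4-(benzyloxy)-3-methoxyphenyl][(tert-butyldimethylsilyl)oxy]methyl}oxolane-2,5-dione | COc1cc([C@H](O[Si](C)(C)C(C)(C)C)[C@H]2C(=O)OC(=O)[C@@H]2[C@H](O)c3ccc(OCc4ccccc4)c(OCc4ccccc4)c3)ccc1OCc1ccccc1 | intermediate (not isolated)
18 | (2S,3S,4S)-2-[3,4-bis(benzyloxy)phenyl]-4-{(R)-[4-(benzyloxy)-3-methoxyphenyl][(tert-butyldimethylsilyl)oxy]methyl}-5-oxooxolane-3-carboxylic acid | COc1cc([C@H](O[Si](C)(C)C(C)(C)C)[C@H]2C(=O)O[C@H](c3ccc(OCc4ccccc4)c(OCc4ccccc4)c3)[C@H]2C(O)=O)ccc1OCc1ccccc1 | intermediate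
19 | (3S,4R,5S)-5-[3,4-bis(benzyloxy)phenyl]-3-{(R)-[4-(benzyloxy)-3-methoxyphenyl][(tert-butyldimethylsilyl)oxy]methyl}-4-(hydroxymethyl)oxolan-2-one | COc1cc([C@H](O[Si](C)(C)C(C)(C)C)[C@H]2C(=O)O[C@H](c3ccc(OCc4ccccc4)c(OCc4ccccc4)c3)[C@H]2CO)ccc1OCc1ccccc1 | intermediate
20 | (3S,4R,5S)-5-[3,4-bis(benzyloxy)phenyl]-3-{(R)-[4-(benzyloxy)-3-methoxyphenyl][(tert-butyldimethylsilyl)oxy]methyl}-4-{[(tert-butyldimethylsilyl)oxy]methyl}oxolan-2-one | COc1cc([C@H](O[Si](C)(C)C(C)(C)C)[C@H]2C(=O)O[C@H](c3ccc(OCc4ccccc4)c(OCc4ccccc4)c3)[C@H]2CO[Si](C)(C)C(C)(C)C)ccc1OCc1ccccc1 | intermediate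
21 | (1S,2R,3R)-1-[3,4-bis(benzyloxy)phenyl]-3-{(R)-[4-(benzyloxy)-3-methoxyphenyl][(tert-butyldimethylsilyl)oxy]methyl}-2-{[(tert-butyldimethylsilyl)oxy]methyl}butane-1,4-diol | COc1cc([C@H](O[Si](C)(C)C(C)(C)C)[C@@H](CO)[C@H](CO[Si](C)(C)C(C)(C)C)[C@H](O)c2ccc(OCc3ccccc3)c(OCc3ccccc3)c2)ccc1OCc1ccccc1 | intermediate
22 | (2R,3R,4S)-4-[3,4-bis(benzyloxy)phenyl]-2-{(R)-[4-(benzyloxy)-3-methoxyphenyl][(tert-butyldimethylsilyl)oxy]methyl}-3-{[(tert-butyldimethylsilyl)oxy]methyl}-4-hydroxybutyl 4-methylbenzenesulfonate | COc1cc([C@H](O[Si](C)(C)C(C)(C)C)[C@@H](COS(=O)(=O)c5ccc(C)cc5)[C@H](CO[Si](C)(C)C(C)(C)C)[C@H](O)c2ccc(OCc3ccccc3)c(OCc3ccccc3)c2)ccc1OCc1ccccc1 | intermediate (not isolated)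
23 | (2S,3R,4R)-2-[3,4-bis(benzyloxy)phenyl]-4-{(R)-[4-(benzyloxy)-3-methoxyphenyl][(tert-butyldimethylsilyl)oxy]methyl}-3-{[(tert-butyldimethylsilyl)oxy]methyl}oxolane | COc1cc([C@H](O[Si](C)(C)C(C)(C)C)[C@H]2CO[C@H](c3ccc(OCc4ccccc4)c(OCc4ccccc4)c3)[C@H]2CO[Si](C)(C)C(C)(C)C)ccc1OCc1ccccc1 | intermediate
24 | (R)-[4-(benzyloxy)-3-methoxyphenyl][(3R,4R,5S)-5-[3,4-bis(benzyloxy)phenyl]-4-(hydroxymethyl)oxolan-3-yl]methanol | COc1cc([C@H](O)[C@H]2CO[C@H](c3ccc(OCc4ccccc4)c(OCc4ccccc4)c3)[C@H]2CO)ccc1OCc1ccccc1 | intermediate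
25 | 4-[(2S,3R,4R)-4-[(R)-hydroxy(4-hydroxy-3-methoxyphenyl)methyl]-3-(hydroxymethyl)oxolan-2-yl]benzene-1,2-diol | COc1cc([C@H](O)[C@H]2CO[C@H](c3ccc(O)c(O)c3)[C@H]2CO)ccc1O | target

Total step count: 14
Longest linear sequence: 14 steps (1 to 25)

Steps most likely to fail

1. Step 7 (the proposed new method). The cobaltate may be unable to reach either epoxide carbon past the two branched silyloxybenzyl groups, the reaction may stall at the β-lactone, or the Lewis acid may isomerise the epoxide or strip a silyl ether. The fallback uses known chemistry, sets out from 10 and comes back at 16. Silylation of 10 (TBSCl, imidazole) would give the bis-silyl alkene F1. Palladium-catalysed oxidative bis(methoxycarbonylation) of F1 (PdCl2 cat., CuCl2 as reoxidant, NaOAc, CO, MeOH) adds two CO2Me groups to the same face of C3=C4 by syn acylpalladation and CO insertion; on the E-alkene this gives the same relative C3/C4 arrangement as double inversion of the trans-epoxide, i.e. the dimethyl succinate F2. The two allylic centres are nearly mirror images, so little facial bias can be expected and F2 would have to be separated from its C3,C4-diastereomer, with loss of roughly half the material accepted. Me3SnOH would then cleave both methyl esters without epimerisation to the diacid F3, and Ac2O would close F3 to 16.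

2. Step 5. Titanium may ionise or open the electron-rich benzylic epoxy alcohol, or oxygen transfer to the hindered alkene may be too slow for the matched preference to show. The fallback sets out from 10 and comes back at 11: a non-directed, reagent-controlled Shi epoxidation with the L-fructose-derived enantiomer of the Shi ketone (KHSO5, K2CO3 buffer, MeCN–dimethoxymethane–water, 0 °C). Its spiro transition state should select the same alkene face without involving the hydroxyl group, and it runs under basic conditions. No further compound is made (F0).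

3. Step 14. Over-reduction may occur, i.e. hydrogenolysis of the benzylic C7–OH or C2–O1 bond once the para-phenols are free. The fallback sets out from 23 and comes back at 25. Hydrogenolysis (H2, Pd/C, EtOAc) would be run on 23, whose C7 oxygen is still shielded by its bulky silyl ether, to give the triphenol F4. Both silyl groups would then be removed with acetic-acid-buffered Bu4NF in THF under argon.

Further compounds
F1 | step 7 | tert-butyl{[(1R,2E,4S)-4-[3,4-bis(benzyloxy)phenyl]-1-[4-(benzyloxy)-3-methoxyphenyl]-4-[(triethylsilyl)oxy]but-2-en-1-yl]oxy}dimethylsilane | COc1cc([C@H](O[Si](C)(C)C(C)(C)C)/C=C/[C@H](O[Si](CC)(CC)CC)c2ccc(OCc3ccccc3)c(OCc3ccccc3)c2)ccc1OCc1ccccc1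
F2 | step 7 | dimethyl (2S,3S)-2-{(S)-[3,4-bis(benzyloxy)phenyl][(triethylsilyl)oxy]methyl}-3-{(R)-[4-(benzyloxy)-3-methoxyphenyl][(tert-butyldimethylsilyl)oxy]methyl}butanedioate | COc1cc([C@H](O[Si](C)(C)C(C)(C)C)[C@@H](C(=O)OC)[C@H](C(=O)OC)[C@H](O[Si](CC)(CC)CC)c2ccc(OCc3ccccc3)c(OCc3ccccc3)c2)ccc1OCc1ccccc1
F3 | step 7 | (2S,3S)-2-{(S)-[3,4-bis(benzyloxy)phenyl][(triethylsilyl)oxy]methyl}-3-{(R)-[4-(benzyloxy)-3-methoxyphenyl][(tert-butyldimethylsilyl)oxy]methyl}butanedioic acid | COc1cc([C@H](O[Si](C)(C)C(C)(C)C)[C@@H](C(=O)O)[C@H](C(=O)O)[C@H](O[Si](CC)(CC)CC)c2ccc(OCc3ccccc3)c(OCc3ccccc3)c2)ccc1OCc1ccccc1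
F0 | step 5 | none | none
F4 | step 14 | 4-[(2S,3R,4R)-4-{(R)-[(tert-butyldimethylsilyl)oxy](4-hydroxy-3-methoxyphenyl)methyl}-3-{[(tert-butyldimethylsilyl)oxy]methyl}oxolan-2-yl]benzene-1,2-diol | COc1cc([C@H](O[Si](C)(C)C(C)(C)C)[C@H]2CO[C@H](c3ccc(O)c(O)c3)[C@H]2CO[Si](C)(C)C(C)(C)C)ccc1O
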